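**Retrosynthetic overview**
1. Target ⇐ its hexamethyl ether by one global O‑demethylation.
2. The dihydrofuran ring is the only ring built; all benzene rings and the stilbene arm are bought. It comes from a formal [4+1] union of an o‑quinone methide with a chiral benzylic sulfonium ylide.
3. Key C2–C3 bond: the veratryl benzylic carbon, an electrophile in the bromide or aldehyde, is used with reversed polarity as the ylide carbanion against the electrophilic methide carbon. O1–C2 then closes with loss of the sulfide, and both stereocentres are set here.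
4. o‑Quinone methide ⇐ 2‑[aryl(tosyl)methyl]phenol ⇐ ArMgCl + salicylaldehyde ⇐ ortho‑formylation of pterostilbene.
5. Ylide ⇐ sulfonium salt ⇐ 3,4‑dimethoxybenzyl bromide + isothiocineole.

Assumption: the ylide from the (1R,4R,5R)‑sulfide is taken to react on the face remote from its gem‑dimethyl carbon, which gives 2S here; if the observed sense is opposite, the (1S,4S,5S)‑sulfide is used with no other change.

**Route**

Step 1
Reactants: 1 pterostilbene, 4‑[(E)‑2‑(3,5‑dimethoxyphenyl)ethenyl]phenol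
Product: 3 2‑hydroxy‑5‑[(E)‑2‑(3,5‑dimethoxyphenyl)ethenyl]benzaldehyde, via salicyl alcohol 2 (not isolated)
Conditions: MgCl2 (1.5 equiv), NEt3 (3.75 equiv), (CH2O)n (7 equiv), MeCN, reflux; then 1 M HCl
Reagents that add atoms: paraformaldehyde (formaldehyde unit), C=O
Why: Magnesium‑mediated ortho‑formylation (Casnati–Skattebøl): the magnesium phenoxide of 1 delivers formaldehyde only ortho to the phenol oxygen to give chelated 2, which a second formaldehyde oxidises by Oppenauer‑type hydride transfer; the stilbene and the dimethoxyaryl ring are untouched and no stereocentre is formed.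

Step 2
Reactants: 3 2‑hydroxy‑5‑[(E)‑2‑(3,5‑dimethoxyphenyl)ethenyl]benzaldehyde; 4 3,5‑dimethoxyphenylmagnesium chloride (2.5 equiv, commercial THF solution)
Product: 5 rac‑2‑[(3,5‑dimethoxyphenyl)(hydroxy)methyl]‑4‑[(E)‑2‑(3,5‑dimethoxyphenyl)ethenyl]phenol
Conditions: THF, 0 °C → rt; cold aq. NH4Cl; crude used at once
Reagents that add atoms: none
Why: Grignard 1,2‑addition to the aldehyde after the first equivalent has deprotonated the phenol; the carbinol centre is formed racemic and is destroyed again in step 5.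

Step 3
Reactants: 5 rac‑2‑[(3,5‑dimethoxyphenyl)(hydroxy)methyl]‑4‑[(E)‑2‑(3,5‑dimethoxyphenyl)ethenyl]phenol
Product: 6 rac‑2‑[(3,5‑dimethoxyphenyl)(4‑methylbenzenesulfonyl)methyl]‑4‑[(E)‑2‑(3,5‑dimethoxyphenyl)ethenyl]phenol
Conditions: 4‑methylbenzenesulfinic acid (1.5 equiv), CH2Cl2, rt
Reagents that add atoms: 4‑methylbenzenesulfinic acid, Cc1ccc(cc1)S(=O)O
Why: SN1‑type substitution of the doubly activated benzhydrol hydroxyl by the sulfur of the sulfinic acid (sulfone formation) gives the bench‑stable precursor from which base later releases the quinone methide; the centre is racemic and is erased in step 5.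

Step 4
Reactants: 7 3,4‑dimethoxybenzyl bromide; 8 (1R,4R,5R)‑4,7,7‑trimethyl‑6‑thiabicyclo[3.2.1]octane (isothiocineole)
Product: 9 (1R,4R,5R)‑6‑[(3,4‑dimethoxyphenyl)methyl]‑4,7,7‑trimethyl‑6‑thiabicyclo[3.2.1]octan‑6‑ium trifluoromethanesulfonate (benzyl group on the exo lone pair)
Conditions: LiOSO2CF3 (5 equiv), CH2Cl2/H2O, rt, 24 h; crystallise
Reagents that add atoms: lithium trifluoromethanesulfonate, [Li+].[O-]S(=O)(=O)C(F)(F)F
Why: SN2 S‑alkylation of the bicyclic sulfide on its less hindered exo lone pair gives a single sulfonium diastereomer, and exchange to the non‑nucleophilic triflate stops the reverse reaction; no carbon stereocentre is formed.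

Step 5
Reactants: 6 rac‑2‑[(3,5‑dimethoxyphenyl)(4‑methylbenzenesulfonyl)methyl]‑4‑[(E)‑2‑(3,5‑dimethoxyphenyl)ethenyl]phenol; 9 sulfonium triflate (1.3 equiv)
Product: 13 (2S,3S)‑2‑(3,4‑dimethoxyphenyl)‑3‑(3,5‑dimethoxyphenyl)‑5‑[(E)‑2‑(3,5‑dimethoxyphenyl)ethenyl]‑2,3‑dihydro‑1‑benzofuran, via o‑quinone methide 10 (not isolated), via sulfonium ylide 11 (not isolated), via betaine 12 (not isolated)
Conditions: Cs2CO3 (3 equiv), MeCN, 0 °C, 12 h; chromatography (removes any cis isomer, returns 8), one recrystallisation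
Reagents that add atoms: none
Why: Proposed new method: Cs2CO3 converts 6 into o‑quinone methide 10 (E1cB loss of sulfinate) and deprotonates 9 to ylide 11, whose carbanion carbon (the veratryl benzylic carbon, an electrophile in 7 or in veratraldehyde, here used with reversed polarity as a d1 α‑oxybenzyl‑anion equivalent) adds to the electrophilic methide carbon of 10 in a conjugate addition driven by re‑aromatisation, after which the phenoxide of betaine 12 displaces the sulfide by 5‑exo‑tet SN2 with inversion; the rigid sulfide fixes the ylide conformation (aryl syn to the sulfur lone pair) and shields the face next to its gem‑dimethyl carbon, which sets C2 as S, and the approach that keeps the two aryl groups apart on the E‑configured 10 sets C3 as S (trans); the closest known reaction types are Corey–Chaykovsky‑type asymmetric epoxidation and aziridination with isothiocineole‑derived benzylsulfonium ylides and the base‑mediated formal [4+1] annulation of 2‑(tosylalkyl)phenol‑derived o‑quinone methides with stabilised sulfur ylides to trans‑2,3‑dihydrobenzofurans.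

Step 6
Reactants: 13 (2S,3S)‑2‑(3,4‑dimethoxyphenyl)‑3‑(3,5‑dimethoxyphenyl)‑5‑[(E)‑2‑(3,5‑dimethoxyphenyl)ethenyl]‑2,3‑dihydro‑1‑benzofuran
Product: 14 4‑[(2S,3S)‑3‑(3,5‑dihydroxyphenyl)‑5‑[(E)‑2‑(3,5‑dihydroxyphenyl)ethenyl]‑2,3‑dihydro‑1‑benzofuran‑2‑yl]benzene‑1,2‑diol
Conditions: BBr3 (12 equiv), CH2Cl2, −78 → 0 °C; MeOH then aq. NaHCO3, argon
Reagents that add atoms: none
Why: Lewis‑acid ether cleavage (BBr3 demethylation) removes the six aryl methyl groups by bromide attack on the boron‑coordinated methyl ethers; C3 has no epimerisation pathway and any reversible C2–O ionisation re‑closes to the favoured trans ring, so (2S,3S) is kept.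

**Compound list**
1 | pterostilbene, 4‑[(E)‑2‑(3,5‑dimethoxyphenyl)ethenyl]phenol | COc1cc(OC)cc(/C=C/c2ccc(O)cc2)c1 | starting material
2 | 2‑(hydroxymethyl)‑4‑[(E)‑2‑(3,5‑dimethoxyphenyl)ethenyl]phenol (as magnesium chelate) | COc1cc(OC)cc(/C=C/c2ccc(O)c(CO)c2)c1 | intermediate (not isolated)
3 | 2‑hydroxy‑5‑[(E)‑2‑(3,5‑dimethoxyphenyl)ethenyl]benzaldehyde | COc1cc(OC)cc(/C=C/c2ccc(O)c(C=O)c2)c1 | intermediate
4 | 3,5‑dimethoxyphenylmagnesium chloride | COc1cc(OC)cc([Mg]Cl)c1 | starting material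
5 | rac‑2‑[(3,5‑dimethoxyphenyl)(hydroxy)methyl]‑4‑[(E)‑2‑(3,5‑dimethoxyphenyl)ethenyl]phenol | COc1cc(OC)cc(/C=C/c2ccc(O)c(C(O)c3cc(OC)cc(OC)c3)c2)c1 | intermediate
6 | rac‑2‑[(3,5‑dimethoxyphenyl)(4‑methylbenzenesulfonyl)methyl]‑4‑[(E)‑2‑(3,5‑dimethoxyphenyl)ethenyl]phenol | COc1cc(OC)cc(/C=C/c2ccc(O)c(C(c3cc(OC)cc(OC)c3)S(=O)(=O)c3ccc(C)cc3)c2)c1 | intermediate
7 | 3,4‑dimethoxybenzyl bromide, 4‑(bromomethyl)‑1,2‑dimethoxybenzene | COc1ccc(CBr)cc1OC | starting material
8 | (1R,4R,5R)‑4,7,7‑trimethyl‑6‑thiabicyclo[3.2.1]octane (isothiocineole; recovered in step 5) | C[C@@H]1CC[C@@H]2C[C@H]1SC2(C)C | starting material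
9 | (1R,4R,5R)‑6‑[(3,4‑dimethoxyphenyl)methyl]‑4,7,7‑trimethyl‑6‑thiabicyclo[3.2.1]octan‑6‑ium trifluoromethanesulfonate, exo S‑benzyl | C[C@@H]1CC[C@@H]2C[C@H]1[S@@+](Cc3ccc(OC)c(OC)c3)C2(C)C.[O-]S(=O)(=O)C(F)(F)F | intermediate
10 | (6E)‑6‑[(3,5‑dimethoxyphenyl)methylidene]‑4‑[(E)‑2‑(3,5‑dimethoxyphenyl)ethenyl]cyclohexa‑2,4‑dien‑1‑one (o‑quinone methide) | O=C1/C(=C/c3cc(OC)cc(OC)c3)C=C(/C=C/c2cc(OC)cc(OC)c2)C=C1 | intermediate (not isolated)
11 | sulfonium ylide of 9, (3,4‑dimethoxyphenyl)methanide on sulfur | C[C@@H]1CC[C@@H]2C[C@H]1[S@@+]([CH-]c3ccc(OC)c(OC)c3)C2(C)C | intermediate (not isolated)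
12 | betaine: 2‑[2‑(3,4‑dimethoxyphenyl)‑1‑(3,5‑dimethoxyphenyl)‑2‑(sulfonio)ethyl]‑4‑[(E)‑2‑(3,5‑dimethoxyphenyl)ethenyl]phenolate, the diastereomer that closes to trans | C[C@@H]1CC[C@@H]2C[C@H]1[S@@+]([C@@H](c3ccc(OC)c(OC)c3)[C@@H](c4cc(OC)cc(OC)c4)c5cc(/C=C/c6cc(OC)cc(OC)c6)ccc5[O-])C2(C)C | intermediate (not isolated)
13 | (2S,3S)‑2‑(3,4‑dimethoxyphenyl)‑3‑(3,5‑dimethoxyphenyl)‑5‑[(E)‑2‑(3,5‑dimethoxyphenyl)ethenyl]‑2,3‑dihydro‑1‑benzofuran | COc1cc(OC)cc(/C=C/c2ccc3c(c2)[C@H](c2cc(OC)cc(OC)c2)[C@@H](c2ccc(OC)c(OC)c2)O3)c1 | intermediate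
14 | 4‑[(2S,3S)‑3‑(3,5‑dihydroxyphenyl)‑5‑[(E)‑2‑(3,5‑dihydroxyphenyl)ethenyl]‑2,3‑dihydro‑1‑benzofuran‑2‑yl]benzene‑1,2‑diol | Oc1cc(O)cc(/C=C/c2ccc3c(c2)[C@H](c2cc(O)cc(O)c2)[C@@H](c2ccc(O)c(O)c2)O3)c1 | target

**Count**
Total steps: 6. Longest linear sequence: 5 (steps 1, 2, 3, 5, 6; step 4 is the side branch).

**Three steps most likely to fail**

Step 5 (key annulation). A semi‑stabilised chiral benzylsulfonium ylide has not been paired with an o‑quinone methide. The liberated sulfinate may dealkylate 9. The electron‑rich benzylic sulfonium centre of 12 may ionise before ring closure, which would lower dr and ee. The fallback keeps the reversed‑polarity logic but uses an acyl anion, and sets out from sulfone 6. Cs2CO3 releases 10 in THF in the presence of 3,4‑dimethoxybenzaldehyde and the carbene from 3‑benzyl‑5‑(2‑hydroxyethyl)‑4‑methylthiazolium chloride (20 mol %). The Breslow intermediate adds to the methide carbon and gives the racemic ketone 1‑(3,4‑dimethoxyphenyl)‑2‑(3,5‑dimethoxyphenyl)‑2‑{2‑hydroxy‑5‑[(E)‑2‑(3,5‑dimethoxyphenyl)ethenyl]phenyl}ethan‑1‑one F1. Its doubly benzylic α‑carbon racemises freely, so transfer hydrogenation with dynamic kinetic resolution ([RuCl(p‑cymene)((S,S)‑TsDPEN)], base‑rich HCO2H/NEt3, DMF, rt) gives (1S,2S)‑1‑(3,4‑dimethoxyphenyl)‑2‑(3,5‑dimethoxyphenyl)‑2‑{2‑hydroxy‑5‑[(E)‑2‑(3,5‑dimethoxyphenyl)ethenyl]phenyl}ethan‑1‑ol F2. Only C2 of F2 matters, because catalytic TsOH in CH2Cl2 at 0 °C closes the ring by SN1 substitution at C1, trans to the C2 aryl group. This comes back to the route at 13.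

Step 3 (sulfone formation). The acid‑labile, very electron‑rich benzhydrol 5 may oligomerise by Friedel–Crafts attack of the dimethoxyaryl rings or the hydroxystilbene before the sulfinic acid traps it. The fallback generates the quinone methide under anionic conditions with no acid, and sets out from aldehyde 3. Boc2O with catalytic DMAP gives tert‑butyl 2‑formyl‑4‑[(E)‑2‑(3,5‑dimethoxyphenyl)ethenyl]phenyl carbonate F3. At −78 °C in THF, 4 (1.05 equiv) adds to the aldehyde, the new alkoxide takes over the Boc group, and on warming to −40 °C the phenoxide expels tert‑butyl carbonate. This forms 10 directly, and ylide 11 (pre‑formed from 9 with KN(SiMe3)2 in THF at −78 °C) is cannulated in. The route is rejoined at 10 and so at 13, without 5 and 6.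

Step 6 (global demethylation). The expected weak points are partial cleavage and damage to the stilbene or the catechol when the free hexaphenol is released into an HBr‑rich quench, rather than loss of the ring. The fallback changes from direct isolation of the polyphenol to a methyl‑to‑acetyl exchange, and sets out from 13. After BBr3 in CH2Cl2 at −78 → 0 °C the mixture is quenched with MeOH at −78 °C, volatiles are stripped cold, and the crude is acetylated at once (Ac2O, pyridine, DMAP). This gives the hexaacetate (2S,3S)‑2‑(3,4‑diacetoxyphenyl)‑3‑(3,5‑diacetoxyphenyl)‑5‑[(E)‑2‑(3,5‑diacetoxyphenyl)ethenyl]‑2,3‑dihydro‑1‑benzofuran F4. F4 is stable to air and silica and can be purified and recrystallised away from partly cleaved or ring‑opened material. Catalytic K2CO3 in MeOH at 0 °C under argon (transesterification) then releases the phenols and comes back to the route at 14. This fallback still depends on BBr3 for the ether cleavage.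

**Further compounds**
F1 | step 5 | rac‑1‑(3,4‑dimethoxyphenyl)‑2‑(3,5‑dimethoxyphenyl)‑2‑{2‑hydroxy‑5‑[(E)‑2‑(3,5‑dimethoxyphenyl)ethenyl]phenyl}ethan‑1‑one | COc1cc(OC)cc(/C=C/c2ccc(O)c(C(C(=O)c3ccc(OC)c(OC)c3)c3cc(OC)cc(OC)c3)c2)c1
F2 | step 5 | (1S,2S)‑1‑(3,4‑dimethoxyphenyl)‑2‑(3,5‑dimethoxyphenyl)‑2‑{2‑hydroxy‑5‑[(E)‑2‑(3,5‑dimethoxyphenyl)ethenyl]phenyl}ethan‑1‑ol | COc1cc(OC)cc(/C=C/c2ccc(O)c([C@@H]([C@H](O)c3ccc(OC)c(OC)c3)c3cc(OC)cc(OC)c3)c2)c1
F3 | step 3 | tert‑butyl 2‑formyl‑4‑[(E)‑2‑(3,5‑dimethoxyphenyl)ethenyl]phenyl carbonate | COc1cc(OC)cc(/C=C/c2ccc(OC(=O)OC(C)(C)C)c(C=O)c2)c1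
F4 | step 6 | (2S,3S)‑2‑(3,4‑diacetoxyphenyl)‑3‑(3,5‑diacetoxyphenyl)‑5‑[(E)‑2‑(3,5‑diacetoxyphenyl)ethenyl]‑2,3‑dihydro‑1‑benzofuran | CC(=O)Oc1cc(OC(C)=O)cc(/C=C/c2ccc3c(c2)[C@H](c2cc(OC(C)=O)cc(OC(C)=O)c2)[C@@H](c2ccc(OC(C)=O)c(OC(C)=O)c2)O3)c1
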